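**Retrosynthetic overview**
1. Feature used: in ring A the chain C5(OH)–C6(OH)–C7(OSO3H)–C8(H) lies between the fusion carbons C4a and C8a. These four carbons and three oxygens are a squaric acid ring reduced at one carbon: C5 is the ketone, C6/C7 the dialkoxyalkene, C8 the sp3 carbon.
2. End game: the O7–S bond (sulfation of the 5,6,7-triol while ring B is silylated), preceded by removal of the O6 and O7 benzyl ethers.
3. Key disconnection C4a–C5: ring A grows out of the four-membered ring of a 4-(4-oxopyran-2-yl)cyclobutenone by thermal 4π opening and 6π closure onto the pyranone C8a=C4a bond.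
4. C8–C8a: palladium-catalysed union of a 4-chlorocyclobutenone (three steps from squaric acid) with the 2-arylpyran-4-one zincated beside its ring oxygen.
5. Ring order: ring B is bought (3,4-dihydroxybenzoic acid), ring C is made first (aroylation of an enaminone, cyclisation), the cyclobutenone is attached, and ring A is formed last.

Key step: step 8

Assumption: the target is drawn as the free hydrogen sulfate, so the last step ends with a cold proton exchange; for storage the triethylammonium or sodium salt would be kept.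

Step 1
Reactants: 1 squaric acid
Product: 2 dibenzyl squarate, 3,4-bis(benzyloxy)cyclobut-3-ene-1,2-dione
Conditions: BnOH (5 equiv), PhMe, Dean–Stark, reflux
Reagents that add atoms: benzyl alcohol, OCc1ccccc1
Why: Squaric acid is a strong vinylogous acid that catalyses its own Fischer-type esterification, and azeotropic removal of water drives both hydroxyls to the vinylogous benzyl esters as in the standard preparation of dialkyl squarates.

Step 2
Reactants: 2 dibenzyl squarate
Product: 3 2,3-bis(benzyloxy)-4-hydroxycyclobut-2-en-1-one (racemic)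
Conditions: LiAlH(OtBu)3 (1.05 equiv), THF, −78 → −30 °C; cold pH 7 buffer
Reagents that add atoms: none
Why: The hindered hydride adds once, in 1,2-fashion, to one of the two equivalent carbonyl groups of a dialkyl squarate (chemoselective carbonyl reduction, the known entry to 4-hydroxycyclobutenones), the aluminium alkoxide blocks a second addition, the neutral quench avoids the acid-induced change to the semisquarate, and the new C4 centre is racemic and is erased in step 8.

Step 3
Reactants: 3 2,3-bis(benzyloxy)-4-hydroxycyclobut-2-en-1-one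
Product: 4 2,3-bis(benzyloxy)-4-chlorocyclobut-2-en-1-one (racemic)
Conditions: 1-chloro-N,N,2-trimethylprop-1-en-1-amine (1.0 equiv), CH2Cl2, 0 °C; concentrated cold and used at once
Reagents that add atoms: 1-chloro-N,N,2-trimethylprop-1-en-1-amine, CC(C)=C(Cl)N(C)C
Why: The α-chloroenamine converts the alcohol into an alkoxyiminium chloride that collapses by chloride substitution at C4 without any free acid (neutral deoxychlorination), so the ionisation that would shift the allyl system and strip a benzyl group is held back; the C4 centre stays racemic.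

Step 4
Reactants: 5 3,4-dihydroxybenzoic acid
Product: 6 tert-butyldimethylsilyl 3,4-bis(tert-butyldimethylsilyloxy)benzoate
Conditions: TBSCl (3.5 equiv), imidazole (7 equiv), DMF, 25 °C
Reagents that add atoms: tert-butyldimethylsilyl chloride, CC(C)(C)[Si](C)(C)Cl
Why: Imidazole-promoted silylation caps both phenols and the acid in one operation, and the silyl ester is the handle for step 5.

Step 5
Reactants: 6 tert-butyldimethylsilyl 3,4-bis(tert-butyldimethylsilyloxy)benzoate
Product: 7 3,4-bis(tert-butyldimethylsilyloxy)benzoyl chloride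
Conditions: (COCl)2 (1.2 equiv), DMF (cat.), CH2Cl2, 0 → 25 °C
Reagents that add atoms: oxalyl chloride, ClC(=O)C(=O)Cl
Why: The chloroiminium salt formed from DMF and oxalyl chloride exchanges a silyl ester directly for the acid chloride and releases the silyl group as its chloride, so that no HCl is formed and the aryl silyl ethers are untouched (Vilsmeier-type acyl chloride formation).

Step 6
Reactants: 7 3,4-bis(tert-butyldimethylsilyloxy)benzoyl chloride; 8 (E)-4-(dimethylamino)but-3-en-2-one
Product: 11 2-[3,4-bis(tert-butyldimethylsilyloxy)phenyl]-4H-pyran-4-one, via lithium dienolate 9 (not isolated), via enaminodiketone 10 (not isolated)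
Conditions: 8, LiN(SiMe3)2 (2.1 equiv), THF, −78 °C; 7, −78 → −20 °C; then CF3CO2H (6 equiv), THF–CH2Cl2, 0 → 25 °C
Reagents that add atoms: none
Why: Kinetic deprotonation at the methyl group gives the cross-conjugated dienolate 9, so that the Claisen-type C-aroylation takes place at that carbon and not at the enamine carbon, and acid then lets the enol oxygen of 10 add to the aminovinyl carbon and expel dimethylamine (6-endo addition–elimination, the standard 4-pyranone synthesis), conditions under which aryl silyl ethers hold.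

Step 7
Reactants: 11 2-[3,4-bis(tert-butyldimethylsilyloxy)phenyl]-4H-pyran-4-one; 4 2,3-bis(benzyloxy)-4-chlorocyclobut-2-en-1-one
Product: 13 2,3-bis(benzyloxy)-4-{6-[3,4-bis(tert-butyldimethylsilyloxy)phenyl]-4-oxo-4H-pyran-2-yl}cyclobut-2-en-1-one (racemic), via pyranonylzinc chloride 12 (not isolated)
Conditions: 11, TMPZnCl·LiCl (TMP = 2,2,6,6-tetramethylpiperidide, 1.2 equiv), THF, 0 → 25 °C; then Pd2(dba)3 (2.5 mol %), P(2-furyl)3 (10 mol %), 4 (1.1 equiv), THF, 0 → 25 °C; pH 7 buffer
Reagents that add atoms: none
Why: TMPZnCl·LiCl removes the most acidic ring proton, the one beside the ring oxygen, as it does at C2 of chromones when no Lewis acid is added (directed zincation), and the zinc reagent, inert towards the cyclobutenone carbonyl, is joined after oxidative addition of zerovalent palladium to the less substituted terminus of the oxocyclobutenyl–palladium intermediate in a Negishi-type version of the known cross-coupling of 4-chlorocyclobutenones, at a temperature below that of ring opening; the new C4 centre is racemic and disappears in step 8.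

Step 8
Reactants: 13 2,3-bis(benzyloxy)-4-{6-[3,4-bis(tert-butyldimethylsilyloxy)phenyl]-4-oxo-4H-pyran-2-yl}cyclobut-2-en-1-one
Product: 16 6,7-bis(benzyloxy)-2-[3,4-bis(tert-butyldimethylsilyloxy)phenyl]-5-hydroxy-4H-chromen-4-one, via inward dienylketene 14 (not isolated), via 4aH-dione tautomer 15 (not isolated)
Conditions: PhMe (0.01 M, dry, degassed), 110 °C
Reagents that add atoms: none
Why: Proposed new method: heating opens the strained ring by conrotatory 4π cleavage of the bond between the carbonyl carbon and C4 (C5–C8 in flavone numbering) and gives dienylketene 14, in which the ketene, the C7=C8 bond and the pyranone C8a=C4a bond form a hexatriene. Disrotatory 6π electrocyclisation joins the ketene carbon to C4a and closes the six-membered carbocycle (ring A) as dione 15, whose C4a–H lies between two carbonyl groups and shifts at once to oxygen, so ring A arrives aromatic with the chelated 5-OH. The closest known reaction type is the thermal benzannulation of 4-alkenyl-, 4-aryl- and 4-heteroarylcyclobutenones (Moore rearrangement and the phenol synthesis from 4-chlorocyclobutenones); new here is a 4-pyranone C=C bond as terminus, which should help because it has little aromatic stabilisation to lose and C4a is the nucleophilic β-carbon of an enol ether that matches the electrophilic ketene carbon. Only the isomer with the pyranonyl group turned inward can close; the electron-poor C8a substituent is not biased against inward rotation, the outward isomer recloses to 13 under the same conditions, and the irreversible aromatisation drains the equilibrium. Site selectivity is structural, since C4a is the only pyranone carbon within reach of the ketene, and the racemic C8 centre of 13 and the transient C4a centre of 15 both vanish, so no stereocentre remains. High dilution and dry, degassed solvent keep the ketene from being trapped by water or by the phenol already formed.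

Step 9
Reactants: 16 6,7-bis(benzyloxy)-2-[3,4-bis(tert-butyldimethylsilyloxy)phenyl]-5-hydroxy-4H-chromen-4-one
Product: 17 2-[3,4-bis(tert-butyldimethylsilyloxy)phenyl]-5,6,7-trihydroxy-4H-chromen-4-one
Conditions: H2 (1 atm), Pd/C (10 wt %), EtOAc–THF, 25 °C; handled under Ar
Reagents that add atoms: none
Why: Catalytic hydrogenolysis cleaves the two benzylic C–O bonds at one atmosphere, where aryl silyl ethers and the cross-conjugated C2=C3 bond of a flavone are not touched.

Step 10
Reactants: 17 2-[3,4-bis(tert-butyldimethylsilyloxy)phenyl]-5,6,7-trihydroxy-4H-chromen-4-one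
Product: 18 triethylammonium 2-[3,4-bis(tert-butyldimethylsilyloxy)phenyl]-5,6-dihydroxy-4-oxo-4H-chromen-7-yl sulfate
Conditions: SO3·NEt3 (1.05 equiv), NEt3 (1.0 equiv), MeCN, 0 → 25 °C, Ar
Reagents that add atoms: sulfur trioxide–triethylamine complex, CC[N+](CC)(CC)S(=O)(=O)[O-]
Why: O-sulfonation with an amine–sulfur trioxide complex goes to the phenoxide that forms first, and with one equivalent of base this should be O7, whose O–H is a vinylogous acid conjugated with the C4 carbonyl through C4a, whereas O5–H is locked in the chelate with that carbonyl and O6–H is flanked on both sides, the same order that gives 7-O-alkyl derivatives from 5,6,7-trihydroxyflavones.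

Step 11
Reactants: 18 triethylammonium 2-[3,4-bis(tert-butyldimethylsilyloxy)phenyl]-5,6-dihydroxy-4-oxo-4H-chromen-7-yl sulfate
Product: 20 6-hydroxyluteolin 7-sulfate, 2-(3,4-dihydroxyphenyl)-5,6-dihydroxy-4-oxo-4H-chromen-7-yl hydrogen sulfate, via desilylated triethylammonium salt 19 (not isolated)
Conditions: NH4F (6 equiv), MeOH, 25 °C; then Dowex 50WX8 (H+ form), H2O–MeOH, 0 °C; freeze-drying
Reagents that add atoms: none
Why: Fluoride attacks silicon and releases the two ring B phenols at near-neutral pH (fluoride desilylation), aryl sulfate monoesters being inert to fluoride and to methanol, and a short cold cation exchange then replaces triethylammonium by a proton.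

**Compound list**
1 | squaric acid | OC1=C(O)C(=O)C1=O | starting material
2 | 3,4-bis(benzyloxy)cyclobut-3-ene-1,2-dione (dibenzyl squarate) | O=C1C(=O)C(OCc2ccccc2)=C1OCc1ccccc1 | intermediate
3 | 2,3-bis(benzyloxy)-4-hydroxycyclobut-2-en-1-one (racemic) | O=C1C(OCc2ccccc2)=C(OCc2ccccc2)C1O | intermediate
4 | 2,3-bis(benzyloxy)-4-chlorocyclobut-2-en-1-one (racemic) | O=C1C(OCc2ccccc2)=C(OCc2ccccc2)C1Cl | intermediate
5 | 3,4-dihydroxybenzoic acid | OC(=O)c1ccc(O)c(O)c1 | starting material
6 | tert-butyldimethylsilyl 3,4-bis(tert-butyldimethylsilyloxy)benzoate | CC(C)(C)[Si](C)(C)OC(=O)c1ccc(O[Si](C)(C)C(C)(C)C)c(O[Si](C)(C)C(C)(C)C)c1 | intermediate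
7 | 3,4-bis(tert-butyldimethylsilyloxy)benzoyl chloride | ClC(=O)c1ccc(O[Si](C)(C)C(C)(C)C)c(O[Si](C)(C)C(C)(C)C)c1 | intermediate
8 | (E)-4-(dimethylamino)but-3-en-2-one | CN(C)/C=C/C(C)=O | starting material
9 | lithium (3E)-4-(dimethylamino)buta-1,3-dien-2-olate | [Li+].[O-]C(=C)/C=C/N(C)C | intermediate
10 | (4E)-1-[3,4-bis(tert-butyldimethylsilyloxy)phenyl]-5-(dimethylamino)pent-4-ene-1,3-dione | CN(C)/C=C/C(=O)CC(=O)c1ccc(O[Si](C)(C)C(C)(C)C)c(O[Si](C)(C)C(C)(C)C)c1 | intermediate
11 | 2-[3,4-bis(tert-butyldimethylsilyloxy)phenyl]-4H-pyran-4-one | O=c1ccoc(-c2ccc(O[Si](C)(C)C(C)(C)C)c(O[Si](C)(C)C(C)(C)C)c2)c1 | intermediate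
12 | {6-[3,4-bis(tert-butyldimethylsilyloxy)phenyl]-4-oxo-4H-pyran-2-yl}zinc chloride (LiCl adduct) | Cl[Zn]c1cc(=O)cc(-c2ccc(O[Si](C)(C)C(C)(C)C)c(O[Si](C)(C)C(C)(C)C)c2)o1 | intermediate
13 | 2,3-bis(benzyloxy)-4-{6-[3,4-bis(tert-butyldimethylsilyloxy)phenyl]-4-oxo-4H-pyran-2-yl}cyclobut-2-en-1-one (racemic) | O=C1C(OCc2ccccc2)=C(OCc2ccccc2)C1c1cc(=O)cc(-c2ccc(O[Si](C)(C)C(C)(C)C)c(O[Si](C)(C)C(C)(C)C)c2)o1 | intermediate
14 | (3E)-2,3-bis(benzyloxy)-4-{6-[3,4-bis(tert-butyldimethylsilyloxy)phenyl]-4-oxo-4H-pyran-2-yl}buta-1,3-dien-1-one (pyranonyl group cis to the ketene-bearing carbon) | O=C=C(OCc1ccccc1)/C(OCc1ccccc1)=C\c1cc(=O)cc(-c2ccc(O[Si](C)(C)C(C)(C)C)c(O[Si](C)(C)C(C)(C)C)c2)o1 | intermediate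
15 | 6,7-bis(benzyloxy)-2-[3,4-bis(tert-butyldimethylsilyloxy)phenyl]-4aH-chromene-4,5-dione (racemic, transient) | O=C1C=C(c2ccc(O[Si](C)(C)C(C)(C)C)c(O[Si](C)(C)C(C)(C)C)c2)OC2=CC(OCc3ccccc3)=C(OCc3ccccc3)C(=O)C12 | intermediate
16 | 6,7-bis(benzyloxy)-2-[3,4-bis(tert-butyldimethylsilyloxy)phenyl]-5-hydroxy-4H-chromen-4-one | O=c1cc(-c2ccc(O[Si](C)(C)C(C)(C)C)c(O[Si](C)(C)C(C)(C)C)c2)oc2cc(OCc3ccccc3)c(OCc3ccccc3)c(O)c12 | intermediate
17 | 2-[3,4-bis(tert-butyldimethylsilyloxy)phenyl]-5,6,7-trihydroxy-4H-chromen-4-one | O=c1cc(-c2ccc(O[Si](C)(C)C(C)(C)C)c(O[Si](C)(C)C(C)(C)C)c2)oc2cc(O)c(O)c(O)c12 | intermediate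
18 | triethylammonium 2-[3,4-bis(tert-butyldimethylsilyloxy)phenyl]-5,6-dihydroxy-4-oxo-4H-chromen-7-yl sulfate | CC[NH+](CC)CC.O=c1cc(-c2ccc(O[Si](C)(C)C(C)(C)C)c(O[Si](C)(C)C(C)(C)C)c2)oc2cc(OS(=O)(=O)[O-])c(O)c(O)c12 | intermediate
19 | triethylammonium 2-(3,4-dihydroxyphenyl)-5,6-dihydroxy-4-oxo-4H-chromen-7-yl sulfate | CC[NH+](CC)CC.O=c1cc(-c2ccc(O)c(O)c2)oc2cc(OS(=O)(=O)[O-])c(O)c(O)c12 | intermediate
20 | 6-hydroxyluteolin 7-sulfate, 2-(3,4-dihydroxyphenyl)-5,6-dihydroxy-4-oxo-4H-chromen-7-yl hydrogen sulfate | O=c1cc(-c2ccc(O)c(O)c2)oc2cc(OS(=O)(=O)O)c(O)c(O)c12 | target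

**Total step count:** 11.
**Longest linear sequence:** 8 steps (5 to 20 through steps 4–11). The squaric acid branch, steps 1–3 and 7–11, is equally long.

**Steps most likely to fail**

Step 8.
- What may go wrong: the ketene may be lost faster than it closes. It can be trapped by the phenol already formed or by traces of water, or it can dimerise. A proton shift in 13 can also move the ring double bond into conjugation with the pyranone and take away the C8–H terminus.
- Fallback: known chemistry only, with ring A taken from a benzene building block and ring C closed last. It sets out from aroyl chloride 7 and comes back at triol 17. Commercial 1-[2,4-bis(benzyloxy)-6-hydroxyphenyl]ethanone is oxidised para to its phenol with K2S2O8 in aqueous NaOH–pyridine (Elbs persulfate oxidation) to potassium 3-acetyl-2,6-bis(benzyloxy)-4-hydroxyphenyl sulfate F1. Dilute HCl hydrolyses this to 1-[2,4-bis(benzyloxy)-3,6-dihydroxyphenyl]ethanone F2. BnBr and K2CO3 in acetone alkylate only the hydroxyl that is not chelated to the acetyl group (Williamson ether synthesis) and give 1-[2,3,4-tris(benzyloxy)-6-hydroxyphenyl]ethanone F3. LiN(SiMe3)2 (3 equiv, THF, −78 °C) followed by 7 gives 1-[3,4-bis(tert-butyldimethylsilyloxy)phenyl]-3-[2,3,4-tris(benzyloxy)-6-hydroxyphenyl]propane-1,3-dione F4 (Baker–Venkataraman-type C-aroylation). Catalytic TsOH in toluene at 80 °C closes ring C to 5,6,7-tris(benzyloxy)-2-[3,4-bis(tert-butyldimethylsilyloxy)phenyl]-4H-chromen-4-one F5. Hydrogenolysis under the conditions of step 9 removes the three benzyl groups and gives 17.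

Step 7.
- What may go wrong: the zinc and lithium chlorides may assist ionisation of chloride 4 with loss of a benzyl group. Carbon–carbon bond formation may drift to the alkoxy-bearing allyl terminus (allylic transposition). The liberated amine may cause a proton shift in the product.
- Fallback: it sets out from pyranone 11 and comes back at 13, and replaces the zinc reagent made in the flask by an isolated, salt-free and amine-free tin partner. 11 is zincated as in step 7 (12) and quenched with I2 to give 2-[3,4-bis(tert-butyldimethylsilyloxy)phenyl]-6-iodo-4H-pyran-4-one F6. Pd(PPh3)4 and Bu3SnSnBu3 in toluene at 100 °C convert it into 2-[3,4-bis(tert-butyldimethylsilyloxy)phenyl]-6-(tributylstannyl)-4H-pyran-4-one F7. Purified F7 is coupled with 4 under PdCl2(PhCN)2 and P(2-furyl)3 in dioxane at 40–50 °C to give 13. This Stille coupling is the combination for which the union of 4-chlorocyclobutenones with 2-metallated heteroarenes is established.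

Step 10.
- What may go wrong: sulfation may spread to O6 or go twice, and the basic medium may move silyl groups. The ionic regioisomers would be hard to separate and to assign.
- Fallback: it sets out from triol 17 and comes back at 19, and fixes the site on neutral, chromatographable compounds before sulfur is introduced. Ac2O in pyridine gives 2-[3,4-bis(tert-butyldimethylsilyloxy)phenyl]-4-oxo-4H-chromene-5,6,7-triyl triacetate F8. PhSH and imidazole in N-methylpyrrolidone at 25 °C remove only the 7-acetate, the ester of the best phenoxide leaving group (the known regioselective 7-O-deacetylation of peracetylated flavones). The product is 2-[3,4-bis(tert-butyldimethylsilyloxy)phenyl]-7-hydroxy-4-oxo-4H-chromene-5,6-diyl diacetate F9. Acetyl migration from O6 to O7 would be uphill, because it would free the less acidic hydroxyl. SO3·NEt3 in MeCN then has a single free hydroxyl to attack and gives triethylammonium 5,6-diacetoxy-2-[3,4-bis(tert-butyldimethylsilyloxy)phenyl]-4-oxo-4H-chromen-7-yl sulfate F10. NH4F with NEt3 in MeOH removes the silyl groups and methanolyses the two aryl acetates to give 19, which the cation exchange of step 11 turns into 20.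

**Further compounds**
F1 | step 8 | potassium 3-acetyl-2,6-bis(benzyloxy)-4-hydroxyphenyl sulfate | [K+].[O-]S(=O)(=O)Oc1c(OCc2ccccc2)cc(O)c(C(C)=O)c1OCc1ccccc1
F2 | step 8 | 1-[2,4-bis(benzyloxy)-3,6-dihydroxyphenyl]ethanone | CC(=O)c1c(O)cc(OCc2ccccc2)c(O)c1OCc1ccccc1
F3 | step 8 | 1-[2,3,4-tris(benzyloxy)-6-hydroxyphenyl]ethanone | CC(=O)c1c(O)cc(OCc2ccccc2)c(OCc2ccccc2)c1OCc1ccccc1
F4 | step 8 | 1-[3,4-bis(tert-butyldimethylsilyloxy)phenyl]-3-[2,3,4-tris(benzyloxy)-6-hydroxyphenyl]propane-1,3-dione | O=C(CC(=O)c1c(O)cc(OCc2ccccc2)c(OCc2ccccc2)c1OCc1ccccc1)c1ccc(O[Si](C)(C)C(C)(C)C)c(O[Si](C)(C)C(C)(C)C)c1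
F5 | step 8 | 5,6,7-tris(benzyloxy)-2-[3,4-bis(tert-butyldimethylsilyloxy)phenyl]-4H-chromen-4-one | O=c1cc(-c2ccc(O[Si](C)(C)C(C)(C)C)c(O[Si](C)(C)C(C)(C)C)c2)oc2cc(OCc3ccccc3)c(OCc3ccccc3)c(OCc3ccccc3)c12
F6 | step 7 | 2-[3,4-bis(tert-butyldimethylsilyloxy)phenyl]-6-iodo-4H-pyran-4-one | O=c1cc(I)oc(-c2ccc(O[Si](C)(C)C(C)(C)C)c(O[Si](C)(C)C(C)(C)C)c2)c1
F7 | step 7 | 2-[3,4-bis(tert-butyldimethylsilyloxy)phenyl]-6-(tributylstannyl)-4H-pyran-4-one | CCCC[Sn](CCCC)(CCCC)c1cc(=O)cc(-c2ccc(O[Si](C)(C)C(C)(C)C)c(O[Si](C)(C)C(C)(C)C)c2)o1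
F8 | step 10 | 2-[3,4-bis(tert-butyldimethylsilyloxy)phenyl]-4-oxo-4H-chromene-5,6,7-triyl triacetate | CC(=O)Oc1cc2oc(-c3ccc(O[Si](C)(C)C(C)(C)C)c(O[Si](C)(C)C(C)(C)C)c3)cc(=O)c2c(OC(C)=O)c1OC(C)=O
F9 | step 10 | 2-[3,4-bis(tert-butyldimethylsilyloxy)phenyl]-7-hydroxy-4-oxo-4H-chromene-5,6-diyl diacetate | Oc1cc2oc(-c3ccc(O[Si](C)(C)C(C)(C)C)c(O[Si](C)(C)C(C)(C)C)c3)cc(=O)c2c(OC(C)=O)c1OC(C)=O
F10 | step 10 | triethylammonium 5,6-diacetoxy-2-[3,4-bis(tert-butyldimethylsilyloxy)phenyl]-4-oxo-4H-chromen-7-yl sulfate | CC[NH+](CC)CC.[O-]S(=O)(=O)Oc1cc2oc(-c3ccc(O[Si](C)(C)C(C)(C)C)c(O[Si](C)(C)C(C)(C)C)c3)cc(=O)c2c(OC(C)=O)c1OC(C)=O
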